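All runs stem from a simulated flask for an exercise; scatter was added.

Freeze one number from the gamma run before reckoning any charge: the clearance rate, meaning the c_Q consumed per minute up to the first reading, here 0.470 M min⁻¹. It is a reading and carries the scatter of the readings behind it.

| flask | Q | remark | time |
|---|---|---|---|
| gamma | 0.44 M | run made earlier |  |
| autumn | 0.40 M |  | 15 min |
| summer | 0.80 M |  | 15 min |
| dawn | 1.5 M |  | 15 min |
| dusk | 3.0 M |  | 15 min |

gamma run (percent of the Q charged)

| time / min | D / % | Q / % |
|---|---|---|
| 0.667 | 72.6 | 28.8 |
| 1.00 | 89.4 | 9.9 |
| 1.50 | 96.2 | 3.9 |
| 2.50 | 100.2 | 1.0 |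
| 4.00 | 99.3 | 0.2 |
| 6.00 | 99.5 | 0 |
| 10.0 | 100.1 | 2.0 |

(scatter of a reading: 1 percentage point)

- what was read earlier has a scatter of 1 percentage point, one standard deviation
- "hardly changes" means that all values lie within two and a half points (for a concentration: within two and a half percent of the largest)

- [D] at the end for autumn, summer, dawn, dusk, in this order
- the shape of the row from first to last (rises all the way / rises, then falls / hardly changes / falls all the way / falls, then rises)

Two chemists dispute what this number does at higher charges. The first holds that the conversion of Q into D is saturated, zero-order in Q, so the clearance rate stays frozen and the clearing time is the charge divided by it. By my own reckoning on her view, dusk clears in 6.39 min, which is shorter than the 15 min allowed, so c_D ends equal to the charge in each flask.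

The second points to gamma, where the specific rate reads 1.87 min⁻¹ up to the first reading and 3.21 min⁻¹ in the next interval, higher as c_Q fell. She reads substrate inhibition and freezes the product of rate and c_Q instead. On her rule dawn clears in 5.44 min, but dusk needs 21.8 min, longer than the time allowed. Dusk then ends at 1.33 M, less than dawn's 1.5 M, so her row rises, then falls.

The forecast stands with the first chemist: 0.4 M, 0.8 M, 1.5 M, 3 M, so that the row rises all the way, with the words “Even read as saturation, the rate is about 0.5 M/min, so 3 M needs roughly 6–10 min.”

The flasks end at 0.400 M, 0.800 M, 1.50 M and 3.00 M: the row rises all the way.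

    Q → D, rate k1*[Q]/(1 + ([Q]/sat1)) (0.370 M, k = 0.0540 s⁻¹)
    Q → X (k = 1.40 × 10⁻⁶ s⁻¹)

At 7.50 min, later than the clearing time of 6.39 min, dusk already holds Q at 0 % and X at 0.0131 % of the charge. The second chemist keeps the stretch of gamma from 0.667 min to 1.00 min, where her rising specific rate was read. On summer, the clearance rate gives a clearing time of 1.70 min, and summer's Q stands under 2.00 % of its charge at 1.86 min.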